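The earlier runs and the new flask were generated by integration from invented constants.

Subtract the protic impurity from the partner first. I call this difference, partner charged minus impurity charged, the surplus S, and it is what I carry through these flasks.

| flask | starting material | partner | second substrate | protic impurity | remark | time |
|---|---|---|---|---|---|---|
| south-west | 0.066 M | 0.0784 M | 0.098 M | 0.098 M | run made earlier |  |
| red | 0.098 M | 0.0784 M | 0.0980 M | 0.0980 M |  | 4.0 h |
| green | 0.098 M | 0.300 M | 0.0980 M | 0.0980 M |  | 15 h |

south-west run (percent of the starting material charged)

| time / min | target / % | starting material / % |
|---|---|---|
| 6.00 | 23.9 | 76.0 |
| 12.0 | 26.0 | 74.3 |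
| 20.0 | 23.4 | 76.5 |
| 30.0 | 20.9 | 79.6 |
| 50.0 | 15.7 | 84.1 |
| 80.0 | 12.1 | 88.0 |

(scatter of a reading: 0.3 percentage points)

- the earlier runs were read with a standard deviation of 0.3 percentage points

1. the winner by amount of target, in percent of the starting material charged; "neither" if no more than 2 percentage points parts them (red / green / neither)
2. how much target is there at the end, in percent of the starting material charged: red
3. how much target is there at the end, in percent of the starting material charged: green

I read the time scales that the readings show, from short to long. The binding of starting material and partner into target comes first: by 6.00 min the south-west run shows 23.9% target, and target plus starting material read 99.9%, so I can read no loss from this pair. But target still climbs to 26.0% at 12.0 min, so the binding is still catching up at 6.00 min. From about 12.0 min on I treat it as in balance, with the ratio of target to starting material following the free partner.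

Next comes the fade. Target reads 26.0% at 12.0 min and about half of that, 12.1%, at 80.0 min. The ratio of target to starting material halves in about 50.5 min by these readings, and I take this as impurity eating the partner.

Red has the south-west run's partner and impurity, so its surplus is the same, −0.0196 M. That is negative, which makes partner the limiting reagent against the impurity, and 4.0 h is longer than that halving time, so I expect red's target to fade. Green has S = 0.202 M. Scaling the halving time by the partner that the impurity meets gives about 16.5 min, far shorter than 15 h, so I expect green's impurity to go early and commit to green. What becomes of green's surplus of 0.202 M over hours lies beyond the last reading.

The forecast says green, with 5% for red (range 2% to 10%) and 54% for green (range 40% to 68%), “assuming no slow side reaction”.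

The flask gives green: 3.96% in red and 26.6% in green.

    starting material + partner ⇌ target (K = 11.0 M⁻¹, k = 100 M⁻¹ h⁻¹)
    second substrate + partner ⇌ second product (K = 4.30 M⁻¹, k = 910 M⁻¹ h⁻¹)
    partner + protic impurity → quenched reagent (k = 27.0 M⁻¹ h⁻¹)
    2 partner → self-condensation product (k = 1.20 M⁻¹ h⁻¹)

Green's surplus of 0.202 M does not stay free. At 15.0 h it stands as 0.0328 M free partner, 0.0382 M bound in target and second product, and 0.131 M spent on self-condensation product, two partner per turn. Green's target stays at 26.6% because target runs back to starting material and partner: the same run without that reverse step holds 100%. Without self-condensation green holds 55.8% target, which is a part of the shortfall.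

A neighbour flask, green with 0.075 M of partner, has S = −0.0230 M, negative like red, so about 23.5% of the impurity should outlast the partner. It ends with 25% of its impurity, 0.18% of its partner and 0.150% target.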